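The plan cuts ring B at C6–C7 and C8–C9. Ring B (C5–C10) is fused to aromatic ring A and carries the benzylic quaternary C9 (C25 methyl) beside C8–H, the B/C junction. This is the retron of an ortho-quinodimethane (C6=C5–C10=C9) adding to a C7=C8 alkene. A benzocyclobutenol whose C9 holds the methyl and a C11–C12 tether to the ring D/E ester, with a vinyl group on C14, opens on heating and closes rings B and C in one operation, setting C8 and C9. Dehydration then gives the 6,7-alkene, and the guaiane unit is joined to the two phenolic oxygens at C3' and C4' to close the dioxane.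

Key step: step 24

Remark: friedelane numbering is used for the triterpene and primed guaiane numbering for the sesquiterpene; α and β have their usual steroid meaning.
Remark (assumption): each chiral catalyst, ligand or auxiliary is written with the configuration that its accepted facial model predicts for the needed centre; if a model should not hold for these substrates, the mirror-image reagent is used.
Remark: in 33 the relative configuration at C6/C9 matters although both centres become planar in 35, because only isomers with the oxygen trans to the C11 tether open productively; the C9 configuration itself is carried as a mixture from 22 on.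

**Ring D/E fragment**

Step 1
Reactants: 1 isoprene; 2 methacrolein
Product: 3 (R)-1,4-dimethylcyclohex-3-ene-1-carbaldehyde
Conditions: (R)-3,3-diphenyl-1-(o-tolyl)tetrahydro-1H,3H-pyrrolo[1,2-c][1,3,2]oxazaborole (10 mol%), Tf2NH (10 mol%), CH2Cl2, −78 → −40 °C
Reagents that add atoms: none
Why: Lewis-acid-catalysed Diels–Alder reaction in which the cationic oxazaborolidine binds the enal and shields one face, so the para adduct should form with C20 set by the catalyst.

Step 2
Reactants: 3 (R)-1,4-dimethylcyclohex-3-ene-1-carbaldehyde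
Product: 4 (R)-1,4-dimethylcyclohex-3-ene-1-carboxylic acid
Conditions: NaClO2, NaH2PO4, 2-methylbut-2-ene, t-BuOH/H2O, 0 °C → rt
Reagents that add atoms: sodium chlorite, [Na+].[O-]Cl=O
Why: Pinnick oxidation converts the α-quaternary aldehyde to the acid, the scavenger protecting the ring alkene from hypochlorite.

Step 3
Reactants: 4 (R)-1,4-dimethylcyclohex-3-ene-1-carboxylic acid
Product: 5 methyl (R)-1,4-dimethylcyclohex-3-ene-1-carboxylate
Conditions: MeI, K2CO3, DMF, rt
Reagents that add atoms: iodomethane, CI
Why: Carboxylate O-alkylation (SN2) gives the methyl ester that is carried to the target as C29.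

Step 4
Reactants: 5 methyl (R)-1,4-dimethylcyclohex-3-ene-1-carboxylate
Product: 6 methyl (1R)-3-hydroxy-1,4-dimethylcyclohexane-1-carboxylate (C3/C4 diastereomers)
Conditions: BH3·THF, THF, 0 °C; then NaOH, H2O2, 0 °C
Reagents that add atoms: hydrogen peroxide, OO
Why: Hydroboration–oxidation places the hydroxyl on the less substituted alkene carbon (C18); the two new centres are uncontrolled and are erased in steps 5 and 6.

Step 5
Reactants: 6 methyl (1R)-3-hydroxy-1,4-dimethylcyclohexane-1-carboxylate
Product: 7 methyl (1R)-1,4-dimethyl-3-oxocyclohexane-1-carboxylate (C4 epimers)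
Conditions: Dess–Martin periodinane, NaHCO3, CH2Cl2, rt
Reagents that add atoms: none
Why: Dess–Martin oxidation of the secondary alcohol gives the 2-methylcyclohexanone needed for annulation; C17 stays epimerisable.

Step 6
Reactants: 7 methyl (1R)-1,4-dimethyl-3-oxocyclohexane-1-carboxylate; 8 pent-1-en-3-one
Product: 11 methyl (1R,4R)-1,4-dimethyl-3-oxo-4-(3-oxopentyl)cyclohexane-1-carboxylate, via ketimine 9 (not isolated), via adduct imine 10 (not isolated)
Conditions: (S)-1-phenylethylamine, TsOH (cat.), toluene, reflux (−H2O); then 8, THF, 40 °C; then AcOH/H2O, rt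
Reagents that add atoms: water, O
Why: Michael addition of the more substituted secondary enamine tautomer of a chiral imine (deracemising alkylation); the phenylethyl group blocks one face, so quaternary C17 is set by the auxiliary whatever the C17 mixture in 7, and hydrolysis frees the 1,5-diketone.

Step 7
Reactants: 11 methyl (1R,4R)-1,4-dimethyl-3-oxo-4-(3-oxopentyl)cyclohexane-1-carboxylate
Product: 12 ring D/E octalone (14-oxo; 13(18)-ene; 13-methyl; 17β-methyl; 20β-methyl; 20α-CO2Me)
Conditions: NaOMe, MeOH, 60 °C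
Reagents that add atoms: none
Why: Intramolecular aldol condensation (second half of a Robinson annulation) closes ring D as the conjugated octalone.

Step 8
Reactants: 12 ring D/E octalone
Product: 13 cis-fused ring D/E decalone (18β-H; 17β-methyl; C13 epimers)
Conditions: H2 (3 atm), Pd/C (10%), KOH (cat.), EtOH, rt
Reagents that add atoms: none
Why: Heterogeneous hydrogenation of a 4-alkyl octalone under basic conditions should add hydrogen to the face of the angular methyl, as in 5β-selective reductions of steroidal enones, setting the cis D/E fusion.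

Step 9
Reactants: 13 cis-fused ring D/E decalone
Product: 14 trimethylsilyl enol ether (13(14)-ene) of 13
Conditions: TMSCl, Et3N, DMF, 110 °C
Reagents that add atoms: chlorotrimethylsilane, C[Si](C)(C)Cl
Why: Thermodynamic silyl enol ether formation; the tetrasubstituted enol ether toward C13 is favoured both by substitution and by the cis ring fusion.

Step 10
Reactants: 14 trimethylsilyl enol ether
Product: 15 13β-allyl-13α-methyl ring D/E 14-ketone
Conditions: Pd2(dba)3 (2.5 mol%), (R)-4-tert-butyl-2-[2-(diphenylphosphino)phenyl]-4,5-dihydrooxazole (6 mol%), diallyl carbonate, Bu4N[Ph3SiF2] (35 mol%), THF, 25 °C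
Reagents that add atoms: diallyl carbonate, C=CCOC(=O)OCC=C
Why: Enantioselective Tsuji–Trost allylation of a fluoride-unmasked tetrasubstituted enolate; the chiral P,N-ligand on palladium controls the face of C–C bond formation, so C13 (α-methyl, β-allyl) is set by the catalyst.

Step 11
Reactants: 15 13β-allyl-13α-methyl ring D/E 14-ketone
Product: 17 ring D/E 14-carbaldehyde (C14 epimers), via enol ether 16 (not isolated)
Conditions: MeOCH2PPh3Cl, KOt-Bu, THF, 0 → 50 °C; then 2 M HCl, THF, rt
Reagents that add atoms: (methoxymethyl)triphenylphosphonium chloride, COC[P+](c1ccccc1)(c1ccccc1)c1ccccc1.[Cl-]; water, O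
Why: Wittig methoxymethylenation followed by enol ether hydrolysis homologates the hindered ketone to the C14 aldehyde (C8 is the new carbon); the C14 epimers converge in step 12.

Step 12
Reactants: 17 ring D/E 14-carbaldehyde
Product: 18 14β-methyl-14α-formyl ring D/E ester
Conditions: KOt-Bu, MeI, THF, 0 °C
Reagents that add atoms: iodomethane, CI
Why: Aldehyde enolate C-methylation forms quaternary C14; in the ring D chair that keeps C13 equatorial on ring E, axial attack is blocked by the axial C18–C19 bond, so methyl iodide should enter equatorially (β) and leave the formyl group α.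

Step 13
Reactants: 18 14β-methyl-14α-formyl ring D/E ester
Product: 19 13β-allyl-14α-vinyl ring D/E ester
Conditions: Ph3PCH3Br, KOt-Bu, THF, 0 °C → rt
Reagents that add atoms: methyltriphenylphosphonium bromide, C[P+](c1ccccc1)(c1ccccc1)c1ccccc1.[Br-]
Why: Wittig methylenation converts the neopentyl aldehyde into the C14 vinyl group (C7=C8), the future dienophile.

Step 14
Reactants: 19 13β-allyl-14α-vinyl ring D/E ester; 20 methyl methacrylate
Product: 21 (E)-enoate (C11=C9) of the ring D/E ester
Conditions: 20 (excess), second-generation Hoveyda–Grubbs catalyst RuCl2(H2IMes)(=CH-C6H4-2-O-i-Pr) (5 mol%), CH2Cl2, 40 °C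
Reagents that add atoms: none
Why: Olefin cross-metathesis; the allyl group reacts, whereas the vinyl group flanked by two quaternary carbons should be too hindered to enter the catalytic cycle, and C9 with its methyl (C25) is introduced.

Step 15
Reactants: 21 (E)-enoate
Product: 22 saturated C6/C29 diester (C9 epimers)
Conditions: Mg, MeOH, rt
Reagents that add atoms: none
Why: Dissolving-metal conjugate reduction saturates only the conjugated enoate; C9 becomes an uncontrolled centre that is planar again in 23 and 35.

Step 16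
Reactants: 22 saturated C6/C29 diester
Product: 23 ketene tert-butyldimethylsilyl methyl acetal (C9=C6)
Conditions: LDA, THF, −78 °C; then TBSCl, HMPA, −78 °C → rt
Reagents that add atoms: tert-butyldimethylsilyl chloride, CC(C)(C)[Si](C)(C)Cl
Why: Kinetic ester enolate formation at C9 (the C29 ester has no α-hydrogen) and O-silylation give the ketene silyl acetal.

**Ring A fragment**

Step 17
Reactants: 24 2-hydroxy-3-methylbenzaldehyde
Product: 25 2-(methoxymethoxy)-3-methylbenzaldehyde
Conditions: MOMCl, i-Pr2NEt, CH2Cl2, 0 °C → rt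
Reagents that add atoms: chloromethyl methyl ether, COCCl
Why: Acetal protection of the phenol (SN1-type alkylation) marks this oxygen (O3) as the one to be freed first.

Step 18
Reactants: 25 2-(methoxymethoxy)-3-methylbenzaldehyde
Product: 27 2-(methoxymethoxy)-3-methylphenol, via aryl formate 26 (not isolated)
Conditions: mCPBA, CH2Cl2, rt; then K2CO3 (cat.), MeOH, 0 °C
Reagents that add atoms: 3-chloroperbenzoic acid, OOC(=O)c1cccc(Cl)c1
Why: Dakin oxidation (Baeyer–Villiger oxidation of an electron-rich benzaldehyde, then formate methanolysis) turns the formyl carbon into the carrier of the second phenolic oxygen (O2).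

Step 19
Reactants: 27 2-(methoxymethoxy)-3-methylphenol
Product: 28 4-bromo-2-(methoxymethoxy)-3-methylphenol
Conditions: NBS, MeCN, −20 °C
Reagents that add atoms: N-bromosuccinimide, O=C1CCC(=O)N1Br
Why: Electrophilic aromatic bromination para to the free hydroxyl should put bromine on the carbon next to the methyl group (the future C5), as in the bromination of m-cresol.

Step 20
Reactants: 28 4-bromo-2-(methoxymethoxy)-3-methylphenol
Product: 29 [4-bromo-2-(methoxymethoxy)-3-methylphenoxy]triisopropylsilane
Conditions: TIPSCl, imidazole, DMF, rt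
Reagents that add atoms: chlorotriisopropylsilane, CC(C)[Si](Cl)(C(C)C)C(C)C
Why: Silylation of the less hindered phenol gives a triisopropylsilyl ether (on O2) that survives base, heat and acid.

**Coupling, key step and ring A/B adjustment**

Step 21
Reactants: 23 ketene silyl acetal; 29 aryl bromide
Product: 31 benzocyclobutenone O-methyl O-tert-butyldimethylsilyl ketal (C9 epimers), via aryne 30 (not isolated)
Conditions: 29 (3 equiv), LiTMP (3.3 equiv), THF, −78 → 0 °C
Reagents that add atoms: none
Why: Deprotonation ortho to bromine and loss of lithium bromide give aryne 30 (only one ortho hydrogen, hence one aryne), which undergoes stepwise [2+2] cycloaddition with the ketene silyl acetal; nucleophilic C9 should attack C10, the aryne carbon remote from the methyl group, and the aryl anion then closes on the oxocarbenium carbon C6, with C9 uncontrolled.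

Step 22
Reactants: 31 mixed ketal
Product: 32 benzocyclobutenone (C6 ketone; C9 methyl and C11 tether)
Conditions: PPTS, acetone/H2O (10:1), rt
Reagents that add atoms: none
Why: Mild acid hydrolysis of the mixed silyl methyl ketal releases the strained ketone without touching the MOM or aryl silyl ethers.

Step 23
Reactants: 32 benzocyclobutenone
Product: 33 benzocyclobutenol (6-OH cis to the C9 methyl and trans to the C11 tether; both C9 epimers)
Conditions: NaBH4, MeOH/THF, −20 °C; chromatographic separation
Reagents that add atoms: none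
Why: Hydride reduction of the cyclobutenone with little expected facial bias; the diastereomers with the hydroxyl trans to the tether are taken on because only they can open to the (E)-tethered diene, and the others can be returned to 32 by oxidation.

Step 24
Reactants: 33 benzocyclobutenol
Product: 37 6α-hydroxy pentacycle (8α-H; 9β-methyl; 3-O-MOM; 2-O-TIPS; C29 methyl ester), via silyl ether 34 (not isolated), via ortho-quinodimethane 35 (not isolated), via cycloadduct silyl ether 36 (not isolated)
Conditions: BSA (3 equiv), BHT (cat.), o-xylene, 135 °C, sealed tube; then PPTS (cat.), MeOH, 0 °C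
Reagents that add atoms: none
Why: BSA silylates the carbinol in the flask, and silyl ether 34 undergoes conrotatory 4π electrocyclic ring opening with the siloxy group turning outward, which also turns the C11 tether (trans to it) outward and gives the (E)-ortho-quinodimethane 35, which cannot tautomerise to an aldehyde. The C14 vinyl group then adds across C6 and C9 in a concerted type 1 intramolecular Diels–Alder reaction driven by the return of ring A aromaticity; the closest known reaction type is the benzocyclobutene to ortho-quinodimethane cycloaddition used for steroids and for triterpenes with an aromatic ring A. Ring B is closed by the [4+2] cycloaddition itself (bonds C6–C7 and C8–C9) and ring C through the four-atom tether C11–C12–C13–C14 as a six-membered chair. The trans C/D fusion forces C15 and C18 to be equatorial on that chair, so both angular methyls (13α, 14β) are axial; C8 is then set by the exo arrangement with C7 equatorial (H-8 axial, α), C9 by the diene geometry with C10 equatorial and the inward methyl axial (β), and C6 by the outward siloxy group (6α). The step needs exo, trans B/C selectivity and needs the cycloaddition to outrun a 1,5-hydrogen shift from the inward C9 methyl; every alternative chair places the aryl carbon C10 or C7 syn-axial to an angular methyl, whereas the wanted one pays only the C9/C14 methyl–methyl contact.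

Step 25
Reactants: 37 6α-hydroxy pentacycle
Product: 38 6,7-dehydro 3-phenol (2-O-TIPS; C29 methyl ester)
Conditions: TsOH·H2O (0.3 equiv), toluene/MeOH (20:1), 70 °C
Reagents that add atoms: none
Why: Acid-catalysed E1 dehydration of the benzylic alcohol (cation stabilised by the para silyloxy group) gives the conjugated 6,7-alkene, and the same acid cleaves the MOM acetal by exchange with methanol, freeing O3 only.

**Guaiane fragment**

Step 26
Reactants: 39 (S)-carvone
Product: 40 trimethylsilyl enol ether of (5S)-dihydrocarvone (C1=C2)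
Conditions: LiB(s-Bu)3H, THF, −78 °C; then TMSCl, Et3N, −78 °C → rt
Reagents that add atoms: chlorotrimethylsilane, C[Si](C)(C)Cl
Why: Conjugate hydride reduction of the enone gives the enolate regiospecifically, and O-silylation fixes it as the tetrasubstituted enol ether; C7' comes from carvone.

Step 27
Reactants: 40 trimethylsilyl enol ether
Product: 41 1-methyl-6-(trimethylsilyloxy)-4-(prop-1-en-2-yl)bicyclo[4.1.0]heptane
Conditions: Et2Zn, CH2I2, CH2Cl2, 0 °C
Reagents that add atoms: diiodomethane, ICI
Why: Simmons–Smith cyclopropanation, in which the electron-rich enol ether should react in preference to the isopropenyl group.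

Step 28
Reactants: 41 siloxycyclopropane
Product: 43 (S)-3-methyl-6-(prop-1-en-2-yl)cyclohept-2-en-1-one, via chloro ketone 42 (not isolated)
Conditions: FeCl3 (2.2 equiv), DMF, 0 °C → rt; then NaOAc, MeOH, reflux
Reagents that add atoms: none
Why: Oxidative cyclopropanol ring expansion; iron trichloride cleaves the internal cyclopropane bond to a β-chloro cycloheptanone, and acetate-induced elimination gives the ring-expanded enone.

Step 29
Reactants: 43 (S)-3-methyl-6-(prop-1-en-2-yl)cyclohept-2-en-1-one; 44 1-bromobut-2-yne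
Product: 46 (3R,6S)-2-(but-2-yn-1-yl)-3-methyl-6-(prop-1-en-2-yl)cycloheptan-1-one (C2 epimers), via silyl enol ether 45 (not isolated)
Conditions: CuCl (5 mol%), NaOt-Bu (5 mol%), (R)-2,2'-bis(di-p-tolylphosphino)-1,1'-binaphthyl (5 mol%), Ph2SiH2, toluene, 0 °C; then Bu4N[Ph3SiF2], 44, CH2Cl2, rt
Reagents that add atoms: none
Why: Copper hydride asymmetric conjugate reduction sets C10' under ligand control (cis to the isopropenyl group), and the silyl enol ether, activated by fluoride, is alkylated at C1'; the C1' configuration is lost later.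

Step 30
Reactants: 46 alkynyl ketone
Product: 47 (3R,6S)-3-methyl-2-(2-oxobutyl)-6-(prop-1-en-2-yl)cycloheptan-1-one
Conditions: NaAuCl4·2H2O (2 mol%), MeOH/H2O (10:1), 65 °C
Reagents that add atoms: water, O
Why: Gold-catalysed alkyne hydration with carbonyl participation (5-exo attack of the ring ketone oxygen) should place the new ketone at C3', giving the 1,4-diketone.

Step 31
Reactants: 47 1,4-diketone
Product: 48 (7S,10R)-guaia-4,11-dien-3-one (C1 epimers)
Conditions: KOH, MeOH, 60 °C
Reagents that add atoms: none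
Why: Intramolecular aldol condensation of the 1,4-diketone forms the 2-methylcyclopentenone; C10' is not acidic and stays untouched.

Step 32
Reactants: 48 (7S,10R)-guaia-4,11-dien-3-one
Product: 51 (7S,10R)-1-hydroxyguaia-4,11-dien-3-one (C1 epimers), via kinetic dienol ether 49 (not isolated), via linear dienol ether 50 (not isolated)
Conditions: LDA, TBSCl, HMPA, THF, −78 °C; then benzene, 50 °C; then DMDO (1.0 equiv), acetone/CH2Cl2, −78 °C; then HF·pyridine, THF, 0 °C
Reagents that add atoms: dimethyldioxirane, CC1(C)OO1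
Why: Vinylogous Rubottom oxidation: kinetic α'-silylation, 1,5-hydrogen shifts within the cyclopentadiene to the most substituted dienol ether, and epoxidation at its electron-rich terminus C1' give the γ-hydroxy enone; the C1' configuration is irrelevant.

Step 33
Reactants: 51 (7S,10R)-1-hydroxyguaia-4,11-dien-3-one
Product: 52 (3R,7S,10R)-guaia-4,11-diene-1,3-diol
Conditions: (S)-1-methyl-3,3-diphenyltetrahydro-1H,3H-pyrrolo[1,2-c][1,3,2]oxazaborole (20 mol%), BH3·SMe2, THF, −20 °C
Reagents that add atoms: none
Why: CBS reduction; the oxazaborolidine differentiates the 2-methylalkenyl side from the CH2 side of the ketone and sets C3' (R), the centre that is inverted in step 34.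

**Union and dioxane closure**

Step 34
Reactants: 38 6,7-dehydro 3-phenol; 52 (3R,7S,10R)-guaia-4,11-diene-1,3-diol
Product: 53 aryl C3–O–C3' ether ((3'S); 1'-OH; 4'(5')-ene; 2-O-TIPS)
Conditions: PPh3, DIAD, toluene, 0 °C → rt
Reagents that add atoms: none
Why: Mitsunobu etherification; the phenol displaces the activated secondary allylic alcohol by SN2 with inversion (C3' becomes S), the tertiary alcohol being inert.

Step 35
Reactants: 53 aryl C3–O–C3' ether
Product: 54 2-phenol of 53
Conditions: TBAF, THF, 0 °C; aq. NH4Cl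
Reagents that add atoms: none
Why: Fluoride-induced cleavage of the aryl silyl ether frees O2.

Step 36
Reactants: 54 2-phenol
Product: 55 CNP0304573.1
Conditions: CSA (10 mol%), 4 Å MS, CH2Cl2, −20 → 0 °C
Reagents that add atoms: none
Why: Acid-catalysed ionisation of the tertiary allylic alcohol gives the C1'–C5'–C4' allyl cation, which the tethered phenol captures at C4' (six-membered ring, intramolecular SN1 allylic etherification), moving the alkene to C1'=C5'; the tether enforces the cis dioxane fusion, so C4' (R) follows from C3'.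

**Compound list**

1 | isoprene | C=CC(C)=C | starting material
2 | methacrolein | CC(=C)C=O | starting material
3 | (R)-1,4-dimethylcyclohex-3-ene-1-carbaldehyde | CC1=CC[C@](C)(C=O)CC1 | intermediate
4 | (R)-1,4-dimethylcyclohex-3-ene-1-carboxylic acid | CC1=CC[C@](C)(C(=O)O)CC1 | intermediate
5 | methyl (R)-1,4-dimethylcyclohex-3-ene-1-carboxylate | CC1=CC[C@](C)(C(=O)OC)CC1 | intermediate
6 | methyl (1R)-3-hydroxy-1,4-dimethylcyclohexane-1-carboxylate (C3/C4 diastereomers) | OC1C[C@](C)(C(=O)OC)CCC1C | intermediate
7 | methyl (1R)-1,4-dimethyl-3-oxocyclohexane-1-carboxylate (C4 epimers) | O=C1C[C@](C)(C(=O)OC)CCC1C | intermediate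
8 | pent-1-en-3-one | C=CC(=O)CC | starting material
9 | ketimine of 7 with (S)-1-phenylethylamine | C[C@H](N=C1C[C@](C)(C(=O)OC)CCC1C)c1ccccc1 | intermediate
10 | imine of the C17 Michael adduct | C[C@H](N=C1C[C@](C)(C(=O)OC)CC[C@]1(C)CCC(=O)CC)c1ccccc1 | intermediate
11 | methyl (1R,4R)-1,4-dimethyl-3-oxo-4-(3-oxopentyl)cyclohexane-1-carboxylate | O=C1C[C@](C)(C(=O)OC)CC[C@]1(C)CCC(=O)CC | intermediate
12 | ring D/E octalone (14-oxo, 13(18)-ene, 13-methyl, 17β-methyl, 20β-methyl, 20α-CO2Me) | CC1=C2C[C@](C)(C(=O)OC)CC[C@]2(C)CCC1=O | intermediate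
13 | cis-fused ring D/E decalone (18β-H, C13 epimers) | CC1[C@@H]2C[C@](C)(C(=O)OC)CC[C@]2(C)CCC1=O | intermediate
14 | trimethylsilyl enol ether of 13 (13(14)-ene) | C[Si](C)(C)OC1=C(C)[C@@H]2C[C@](C)(C(=O)OC)CC[C@]2(C)CC1 | intermediate
15 | 13β-allyl-13α-methyl ring D/E 14-ketone | C=CC[C@@]1(C)[C@@H]2C[C@](C)(C(=O)OC)CC[C@]2(C)CCC1=O | intermediate
16 | 14-(methoxymethylene) enol ether | C=CC[C@@]1(C)[C@@H]2C[C@](C)(C(=O)OC)CC[C@]2(C)CCC1=COC | intermediate
17 | ring D/E 14-carbaldehyde (C14 epimers) | C=CC[C@@]1(C)[C@@H]2C[C@](C)(C(=O)OC)CC[C@]2(C)CCC1C=O | intermediate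
18 | 14β-methyl-14α-formyl ring D/E ester | C=CC[C@@]1(C)[C@@H]2C[C@](C)(C(=O)OC)CC[C@]2(C)CC[C@]1(C)C=O | intermediate
19 | 13β-allyl-14α-vinyl ring D/E ester | C=CC[C@@]1(C)[C@@H]2C[C@](C)(C(=O)OC)CC[C@]2(C)CC[C@]1(C)C=C | intermediate
20 | methyl methacrylate | C=C(C)C(=O)OC | starting material
21 | (E)-enoate (C11=C9) of the ring D/E ester | COC(=O)/C(C)=C/C[C@@]1(C)[C@@H]2C[C@](C)(C(=O)OC)CC[C@]2(C)CC[C@]1(C)C=C | intermediate
22 | saturated C6/C29 diester (C9 epimers) | COC(=O)C(C)CC[C@@]1(C)[C@@H]2C[C@](C)(C(=O)OC)CC[C@]2(C)CC[C@]1(C)C=C | intermediate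
23 | ketene tert-butyldimethylsilyl methyl acetal (E/Z mixture) | COC(O[Si](C)(C)C(C)(C)C)=C(C)CC[C@@]1(C)[C@@H]2C[C@](C)(C(=O)OC)CC[C@]2(C)CC[C@]1(C)C=C | intermediate
24 | 2-hydroxy-3-methylbenzaldehyde | Cc1cccc(C=O)c1O | starting material
25 | 2-(methoxymethoxy)-3-methylbenzaldehyde | COCOc1c(C)cccc1C=O | intermediate
26 | 2-(methoxymethoxy)-3-methylphenyl formate | COCOc1c(C)cccc1OC=O | intermediate
27 | 2-(methoxymethoxy)-3-methylphenol | COCOc1c(C)cccc1O | intermediate
28 | 4-bromo-2-(methoxymethoxy)-3-methylphenol | COCOc1c(C)c(Br)ccc1O | intermediate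
29 | [4-bromo-2-(methoxymethoxy)-3-methylphenoxy]triisopropylsilane | COCOc1c(C)c(Br)ccc1O[Si](C(C)C)(C(C)C)C(C)C | intermediate
30 | 3-(methoxymethoxy)-4-methyl-2-(triisopropylsilyloxy) aryne (C5≡C10) | COCOC1=C(C)C#CC=C1O[Si](C(C)C)(C(C)C)C(C)C | intermediate
31 | benzocyclobutenone O-methyl O-TBS ketal (C6 and C9 mixtures) | COCOc1c(C)c2c(cc1O[Si](C(C)C)(C(C)C)C(C)C)C(C)(CC[C@@]1(C)[C@@H]3C[C@](C)(C(=O)OC)CC[C@]3(C)CC[C@]1(C)C=C)C2(OC)O[Si](C)(C)C(C)(C)C | intermediate
32 | benzocyclobutenone (C9 epimers) | COCOc1c(C)c2c(cc1O[Si](C(C)C)(C(C)C)C(C)C)C(C)(CC[C@@]1(C)[C@@H]3C[C@](C)(C(=O)OC)CC[C@]3(C)CC[C@]1(C)C=C)C2=O | intermediate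
33 | benzocyclobutenol (6-OH trans to the C11 tether; both C9 epimers) | COCOc1c(C)c2c(cc1O[Si](C(C)C)(C(C)C)C(C)C)C(C)(CC[C@@]1(C)[C@@H]3C[C@](C)(C(=O)OC)CC[C@]3(C)CC[C@]1(C)C=C)C2O | intermediate
34 | trimethylsilyl ether of 33 | COCOc1c(C)c2c(cc1O[Si](C(C)C)(C(C)C)C(C)C)C(C)(CC[C@@]1(C)[C@@H]3C[C@](C)(C(=O)OC)CC[C@]3(C)CC[C@]1(C)C=C)C2O[Si](C)(C)C | intermediate
35 | ortho-quinodimethane (siloxy and C11 tether outward, C9 methyl inward) | COCOC1=C(C)/C(=C\O[Si](C)(C)C)/C(=C(\C)CC[C@@]2(C)[C@@H]3C[C@](C)(C(=O)OC)CC[C@]3(C)CC[C@]2(C)C=C)C=C1O[Si](C(C)C)(C(C)C)C(C)C | intermediate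
36 | 6α-(trimethylsilyloxy) pentacycle | COCOc1c(C)c2c(cc1O[Si](C(C)C)(C(C)C)C(C)C)[C@]3(C)CC[C@@]4(C)[C@@H]5C[C@](C)(C(=O)OC)CC[C@]5(C)CC[C@]4(C)[C@H]3C[C@@H]2O[Si](C)(C)C | intermediate
37 | 6α-hydroxy pentacycle (8α-H, 9β-methyl, 3-O-MOM, 2-O-TIPS) | COCOc1c(C)c2c(cc1O[Si](C(C)C)(C(C)C)C(C)C)[C@]3(C)CC[C@@]4(C)[C@@H]5C[C@](C)(C(=O)OC)CC[C@]5(C)CC[C@]4(C)[C@H]3C[C@@H]2O | intermediate
38 | 6,7-dehydro 3-phenol (2-O-TIPS) | Oc1c(C)c2c(cc1O[Si](C(C)C)(C(C)C)C(C)C)[C@]3(C)CC[C@@]4(C)[C@@H]5C[C@](C)(C(=O)OC)CC[C@]5(C)CC[C@]4(C)[C@H]3C=C2 | intermediate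
39 | (S)-carvone | CC1=CC[C@@H](CC1=O)C(C)=C | starting material
40 | trimethylsilyl enol ether of (5S)-dihydrocarvone | CC1=C(O[Si](C)(C)C)C[C@@H](C(C)=C)CC1 | intermediate
41 | 1-methyl-6-(trimethylsilyloxy)-4-(prop-1-en-2-yl)bicyclo[4.1.0]heptane (cyclopropane diastereomers) | CC12CC[C@H](C(C)=C)CC1(O[Si](C)(C)C)C2 | intermediate
42 | (6S)-3-chloro-3-methyl-6-(prop-1-en-2-yl)cycloheptan-1-one | C=C(C)[C@H]1CCC(C)(Cl)CC(=O)C1 | intermediate
43 | (S)-3-methyl-6-(prop-1-en-2-yl)cyclohept-2-en-1-one | C=C(C)[C@H]1CCC(C)=CC(=O)C1 | intermediate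
44 | 1-bromobut-2-yne | CC#CCBr | starting material
45 | diphenylsilyl enol ether of (3R,6S)-3-methyl-6-(prop-1-en-2-yl)cycloheptanone | C=C(C)[C@H]1CC[C@@H](C)C=C(O[SiH](c2ccccc2)c2ccccc2)C1 | intermediate
46 | (3R,6S)-2-(but-2-yn-1-yl)-3-methyl-6-(prop-1-en-2-yl)cycloheptan-1-one (C2 epimers) | C=C(C)[C@H]1CC[C@@H](C)C(CC#CC)C(=O)C1 | intermediate
47 | (3R,6S)-3-methyl-2-(2-oxobutyl)-6-(prop-1-en-2-yl)cycloheptan-1-one | C=C(C)[C@H]1CC[C@@H](C)C(CC(=O)CC)C(=O)C1 | intermediate
48 | (7S,10R)-guaia-4,11-dien-3-one (C1 epimers) | C=C(C)[C@H]1CC[C@@H](C)C2CC(=O)C(C)=C2C1 | intermediate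
49 | 3-(TBS-oxy)guaia-2,4,11-triene (kinetic dienol ether) | C=C(C)[C@H]1CC[C@@H](C)C2C=C(O[Si](C)(C)C(C)(C)C)C(C)=C2C1 | intermediate
50 | 3-(TBS-oxy)guaia-1(5),3,11-triene (linear dienol ether) | C=C(C)[C@H]1CC[C@@H](C)C2=C(C1)C(C)=C(O[Si](C)(C)C(C)(C)C)C2 | intermediate
51 | (7S,10R)-1-hydroxyguaia-4,11-dien-3-one (C1 epimers) | C=C(C)[C@H]1CC[C@@H](C)C2(O)CC(=O)C(C)=C2C1 | intermediate
52 | (3R,7S,10R)-guaia-4,11-diene-1,3-diol (C1 epimers) | C=C(C)[C@H]1CC[C@@H](C)C2(O)C[C@@H](O)C(C)=C2C1 | intermediate
53 | aryl C3–O–C3' ether ((3'S), 1'-OH, 2-O-TIPS) | C=C(C)[C@H]1CC[C@@H](C)C2(O)C[C@H](Oc3c(C)c4c(cc3O[Si](C(C)C)(C(C)C)C(C)C)[C@]5(C)CC[C@@]6(C)[C@@H]7C[C@](C)(C(=O)OC)CC[C@]7(C)CC[C@]6(C)[C@H]5C=C4)C(C)=C2C1 | intermediate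
54 | 2-phenol of 53 | C=C(C)[C@H]1CC[C@@H](C)C2(O)C[C@H](Oc3c(C)c4c(cc3O)[C@]5(C)CC[C@@]6(C)[C@@H]7C[C@](C)(C(=O)OC)CC[C@]7(C)CC[C@]6(C)[C@H]5C=C4)C(C)=C2C1 | intermediate
55 | CNP0304573.1 | C=C(C)[C@H]1CC[C@@H](C)C2=C(C1)[C@@]1(C)Oc3cc4c(c(C)c3O[C@H]1C2)C=C[C@H]1[C@@]4(C)CC[C@@]2(C)[C@@H]3C[C@](C)(C(=O)OC)CC[C@]3(C)CC[C@]12C | target

**Count and risks**

Total step count: 36. Longest linear sequence: 24 steps (steps 1–16, 21–25 and 34–36).

Steps most likely to fail:

1. Step 24. A 1,5-hydrogen shift from the inward C9 methyl of 35 may outrun the hindered cycloaddition, the exo/chair preference may erode, and the material with the wrong C6/C9 relationship is lost. The fallback sets out from 33, using all four diastereomers. Catalytic KOt-Bu in THF at 0 °C opens the cyclobutenoxide to the ortho-alkylbenzaldehyde F1. Irradiation of F1 (350 nm, toluene, rt) then generates the hydroxy ortho-quinodimethane by photoenolisation; the (Z)-dienol reverts to F1, and the (E)-dienol cyclises at ambient temperature. This photoenolisation/Diels–Alder route comes back to the route at 37.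

2. Step 21. Addition of the hindered, tetrasubstituted ketene acetal to the aryne may be slow or poorly regioselective, and ene-type or protonation pathways may take over. The fallback sets out from 29 and 22. Compound 29 is lithiated ortho to bromine (LiTMP, THF, −78 °C) and quenched with iodine before the aryne can form, giving the bromo iodo arene F2. The lithium enolate of 22 (LiNCy2) is then arylated at C9 with F2 under Pd(dba)2/P(t-Bu)3 catalysis, the carbon–iodine bond reacting first, to give the α-aryl ester F3. Bromine–lithium exchange (t-BuLi, THF, −100 °C) and closure of the aryllithium onto the C6 ester give the cyclobutenone; the fallback comes back to the route at 32.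

3. Step 34. Substitution by the doubly ortho-substituted phenol may be slow, so that the activated allylic alcohol eliminates toward a cyclopentadiene. The fallback sets out from 51, which is reduced with the (R)-oxazaborolidine and BH3·SMe2 to the C3' epimer, (3S,7S,10R)-guaia-4,11-diene-1,3-diol F4. Methyl chloroformate and pyridine convert only its secondary hydroxyl into the allylic methyl carbonate F5. Palladium-catalysed allylic etherification of F5 with 38 (Pd2(dba)3, dppf, THF, rt) proceeds with net retention and comes back to the route at 53.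

Further compounds

F1 | step 24 | ortho-alkylbenzaldehyde (C6 formyl on C5; C9–H with methyl and C11 tether on C10) | COCOc1c(C)c(C=O)c(cc1O[Si](C(C)C)(C(C)C)C(C)C)C(C)CC[C@@]1(C)[C@@H]2C[C@](C)(C(=O)OC)CC[C@]2(C)CC[C@]1(C)C=C
F2 | step 21 | [4-bromo-5-iodo-2-(methoxymethoxy)-3-methylphenoxy]triisopropylsilane | COCOc1c(C)c(Br)c(I)cc1O[Si](C(C)C)(C(C)C)C(C)C
F3 | step 21 | C9-aryl ester (aryl C10 bonded to C9; C5–Br; C6 methyl ester) | COCOc1c(C)c(Br)c(cc1O[Si](C(C)C)(C(C)C)C(C)C)C(C)(CC[C@@]1(C)[C@@H]2C[C@](C)(C(=O)OC)CC[C@]2(C)CC[C@]1(C)C=C)C(=O)OC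
F4 | step 34 | (3S,7S,10R)-guaia-4,11-diene-1,3-diol | C=C(C)[C@H]1CC[C@@H](C)C2(O)C[C@H](O)C(C)=C2C1
F5 | step 34 | (3S,7S,10R)-1-hydroxyguaia-4,11-dien-3-yl methyl carbonate | C=C(C)[C@H]1CC[C@@H](C)C2(O)C[C@H](OC(=O)OC)C(C)=C2C1
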